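## Retrosynthetic overview

1. The strategy rests on this feature: the cyclohexene C3a–C4–C5–C6–C7–C7a is cis-fused through C6–C7 to the cyclobutane C6–C7–C3'–C8', whose C3' is at the ketone oxidation level. In addition, C3a, C3 and C8–C11 map onto the six carbons of norleucine (carboxyl carbon to C3a, α-carbon to C3, side chain to the butylidene).
2. The (Z)-C3=C8 butylidene is made last, from a 3-butyl butenolide by oxygenation at C3 and dehydration. The C3 stereocentre is erased there, after it has relayed its chirality to C6 and C7.
3. The spirophthalide ring comes from convex-face addition of a 2-(ethoxycarbonyl)phenyl magnesium reagent to the C3' cyclobutanone and lactonisation. The C8' propyl group comes from propanal by aldol condensation and convex-face hydrogenation.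
4. Key disconnection: C5–C6 and C7–C7a, by a Diels–Alder reaction of (R)-5-butyl-4-vinylfuran-2(5H)-one with cyclobutenone. This closes the cyclohexene and brings in the four-membered ring intact.
5. The diene comes from D-norleucine (butenolide ring by Dieckmann closure, C1 and C7a from acetate, C4 and C5 by Stille vinylation); cyclobutenone from 3-oxocyclobutanecarboxylic acid. Ring order: butenolide, then cyclohexene, then phthalide lactone.

Key step: step 9

Remark on locants: target locants are used throughout (lactone C1(=O), O2, C3, C3a, C4–C7, C7a; C8 is the first butyl or butylidene carbon; C3' is the cyclobutane carbonyl or spiro carbon, C8' the other non-fused cyclobutane carbon).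

Remark on C3: after step 9 the C3–H is acidic (γ-position of a butenolide) and is expected to epimerise in the basic steps. Compounds 13 to 25 are therefore carried as C3 epimer pairs with fixed C6 and C7, and they converge when C3 becomes sp2 in step 17.

## Route

Step 1
Reactants: 1 D-norleucine
Product: 2 (R)-2-hydroxyhexanoic acid
Conditions: NaNO2, 1 M H2SO4 (aq), 0 °C to rt
Reagents that add atoms: water, O
Why: Diazotisation of the α-amino acid with neighbouring carboxylate participation should replace nitrogen by hydroxyl with net retention (double inversion), so the R configuration of 1 is kept.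

Step 2
Reactants: 2 (R)-2-hydroxyhexanoic acid
Product: 3 methyl (R)-2-hydroxyhexanoate
Conditions: MeOH, H2SO4 (cat.), reflux
Reagents that add atoms: methanol, CO
Why: Fischer esterification acts only at the carboxyl group and leaves the stereocentre untouched.

Step 3
Reactants: 3 methyl (R)-2-hydroxyhexanoate
Product: 4 methyl (R)-2-acetoxyhexanoate
Conditions: Ac2O, pyridine, DMAP (cat.), CH2Cl2, 0 °C to rt
Reagents that add atoms: acetic anhydride, CC(=O)OC(C)=O
Why: DMAP-catalysed O-acetylation of the secondary alcohol installs the two carbons that become C1 and C7a without touching the C–O stereocentre.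

Step 4
Reactants: 4 methyl (R)-2-acetoxyhexanoate
Product: 5 (R)-5-butyl-4-hydroxyfuran-2(5H)-one
Conditions: LiHMDS (2.2 equiv), THF, −78 °C to −20 °C; then 1 M HCl
Reagents that add atoms: none
Why: Dieckmann condensation of the acetate enolate onto the methyl ester (5-exo-trig) closes the tetronic acid ring, and the second equivalent of base holds the product as its tetronate, which is not acidic at the butyl-bearing carbon, a reaction type established for O-acetyl α-hydroxy esters without loss of configuration.

Step 5
Reactants: 5 (R)-5-butyl-4-hydroxyfuran-2(5H)-one
Product: 6 (R)-2-butyl-5-oxo-2,5-dihydrofuran-3-yl trifluoromethanesulfonate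
Conditions: Tf2O, iPr2NEt, CH2Cl2, −78 °C
Reagents that add atoms: triflic anhydride, O=S(=O)(OS(=O)(=O)C(F)(F)F)C(F)(F)F
Why: O-sulfonylation of the vinylogous acid gives the enol triflate, and the hindered base at low temperature should avoid deprotonation of the acidic γ-hydrogen and hence racemisation.

Step 6
Reactants: 6 (R)-2-butyl-5-oxo-2,5-dihydrofuran-3-yl trifluoromethanesulfonate; 7 tributyl(vinyl)stannane
Product: 8 (R)-5-butyl-4-vinylfuran-2(5H)-one
Conditions: Pd(PPh3)4 (5 mol %), LiCl, THF, 60 °C
Reagents that add atoms: none
Why: Stille cross-coupling of the electron-poor enol triflate with the vinylstannane runs without base, so the base-labile stereocentre next to the new diene should survive.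

Step 7
Reactants: 9 3-oxocyclobutanecarboxylic acid
Product: 10 3-bromocyclobutanone
Conditions: HgO, Br2, MgSO4, CH2Cl2, reflux
Reagents that add atoms: bromine, BrBr
Why: Hunsdiecker-type bromodecarboxylation (Cristol–Firth variant) exchanges the carboxyl group for bromine through the acyl hypobromite and an alkyl radical, and the ketone is inert to it.

Step 8
Reactants: 10 3-bromocyclobutanone
Product: 11 cyclobutenone
Conditions: Bu3N, neat, rt, reduced pressure, distilled into a −78 °C trap; used at once as a cold CH2Cl2 solution
Reagents that add atoms: none
Why: β-Elimination of HBr from the β-bromo ketone (E1cB) gives the strained enone, and removing it from the base as it forms limits oligomerisation.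

Step 9
Reactants: 8 (R)-5-butyl-4-vinylfuran-2(5H)-one; 11 cyclobutenone
Product: 12 (3R,6S,7R,7aR)-tricyclic keto lactone (3-butyl lactone with C3a=C4 alkene and cis-fused cyclobutanone C6–C7–C3'(=O)–C8'H2; H6 H7 H7a all cis)
Conditions: ZnCl2 (0.5 equiv), CH2Cl2, −20 °C to rt; 11 (3 equiv) added in portions
Reagents that add atoms: none
Why: A concerted, asynchronous [4+2] cycloaddition is expected in which the vinyl terminus C5 of the diene C7a=C3a–C4=C5 bonds to the β-carbon C6 of ZnCl2-bound cyclobutenone while C7a closes onto the α-carbon C7, the ring strain of the dienophile lowering the distortion cost; the closest known reaction type is the Lewis-acid-promoted Diels–Alder reaction of cyclobutenone with acyclic and semicyclic dienes, and 4-vinylbutenolides are known dienes. The cyclohexene C3a–C4–C5–C6–C7–C7a is closed by intermolecular annulation, both σ-bonds C5–C6 and C7–C7a being formed suprafacially on each partner in the same step. C6 and C7 must be cis because the dienophile alkene is held cis in the four-membered ring, and their absolute sense, like that of the transient centre C7a, follows from the endo placement of the C3' carbonyl under C3a–C4 combined with approach to the diene face opposite the butyl group on C3. The step needs regioselectivity (C5 to C6, the two carbonyl-bearing termini C7a and C7 joined), endo selectivity and facial selectivity: the first rests on the larger HOMO coefficient at the terminus remote from the lactone carbonyl meeting the larger LUMO coefficient at the enone β-carbon, the second on secondary orbital overlap reinforced by the Lewis acid and the small bulk of the four-membered ring, the third on the butyl group of the stereocentre flanking C3a. Because C3 and C7a are still stereocentres in 12, every minor isomer is a diastereomer and is removed by chromatography before those centres are erased, which secures the enantiomeric purity of C6 and C7.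

Step 10
Reactants: 12 (3R,6S,7R,7aR)-tricyclic keto lactone
Product: 13 (6S,7R)-3-butyl butenolide ketone (alkene C3a=C7a; cis-fused cyclobutanone; C3 epimers)
Conditions: DBU (0.2 equiv), CH2Cl2, 0 °C to rt
Reagents that add atoms: none
Why: Base-mediated prototropic shift through the lactone dienolate (H7a removed, C4 protonated) moves the alkene into conjugation as the tetrasubstituted butenolide, the thermodynamic isomer, while C6 and C7 are held by the cis ring fusion.

Step 11
Reactants: 13 (6S,7R)-3-butyl butenolide ketone; 14 propanal
Product: 16 β-hydroxy ketone (1-hydroxypropyl at C8'; mixture at C8' and the carbinol carbon), via dilithium dianion 15 (not isolated)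
Conditions: LDA (2.2 equiv), THF, −78 °C; then 14 (1.05 equiv), −78 °C; AcOH quench
Reagents that add atoms: none
Why: In this directed aldol addition the first equivalent of base parks the acidic C3–H as the aromatic furanolate and the second forms the kinetic cyclobutanone enolate at the unhindered C8' methylene, which as the more basic and less delocalised site of the dianion should take up the one equivalent of aldehyde.

Step 12
Reactants: 16 β-hydroxy ketone
Product: 18 (E)-C8'-propylidene cyclobutanone, via methanesulfonate 17 (not isolated)
Conditions: MsCl, Et3N, CH2Cl2, 0 °C; then DBU, rt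
Reagents that add atoms: none
Why: Mesylation and E1cB elimination complete the aldol condensation to the conjugated enone, whose alkene geometry is without consequence because both isomers give the same hydrogenation product, and DBU returns any deconjugated lactone to the butenolide.

Step 13
Reactants: 18 (E)-C8'-propylidene cyclobutanone
Product: 19 (6S,7R,8'R)-C8'-propyl cyclobutanone (propyl cis to C5, on the concave face)
Conditions: H2 (1 atm), 10% Pd/C, EtOAc, rt, stopped at one equivalent
Reagents that add atoms: none
Why: Heterogeneous hydrogenation should deliver hydrogen to the exocyclic enone alkene from the convex face of the cis-fused bicyclo[4.2.0] unit (the face of H6), which places H8' cis to H6 and H7 and the propyl group on the concave face, while the tetrasubstituted C3a=C7a alkene and the ketone are not reduced.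

Step 14
Reactants: 19 (6S,7R,8'R)-C8'-propyl cyclobutanone; 20 ethyl 2-iodobenzoate
Product: 23 (6S,7R,8'R,3'R)-spirophthalide 3-butyl butenolide (C3 epimers), via arylmagnesium chloride 21 (not isolated), via chloromagnesium alkoxide 22 (not isolated)
Conditions: 20 (2.5 equiv), iPrMgCl·LiCl, THF, −40 °C; LaCl3·2LiCl, then 19, −78 °C to rt; aq NH4Cl
Reagents that add atoms: none
Why: Iodine–magnesium exchange gives the ester-bearing aryl magnesium reagent, which with LaCl3·2LiCl to suppress enolisation should add to the strained cyclobutanone from the convex face, anti to both the C8' propyl group and C7a, and the tertiary alkoxide then acylates on the neighbouring ethyl ester (5-exo-trig lactonisation), fixing C3' as R with the lactone oxygen cis to the propyl group.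

Step 15
Reactants: 23 (6S,7R,8'R,3'R)-spirophthalide 3-butyl butenolide
Product: 24 1-(triisopropylsilyloxy)furan (furan O2–C1=C7a–C3a=C3; C3 no longer a stereocentre)
Conditions: TIPSOTf, Et3N, CH2Cl2, 0 °C
Reagents that add atoms: triisopropylsilyl triflate, CC(C)[Si](C(C)C)(C(C)C)OS(=O)(=O)C(F)(F)F
Why: Soft enolisation and O-silylation of the butenolide at its γ-hydrogen on C3 gives the aromatic 2-silyloxyfuran, the only enolisable position that leads to an aromatic product, and the phthalide has no α-hydrogen.

Step 16
Reactants: 24 1-(triisopropylsilyloxy)furan
Product: 25 3-butyl-3-hydroxy butenolide (lactol at C3; C3 epimers)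
Conditions: DMDO, acetone/CH2Cl2, −78 °C to 0 °C; then H2O, Amberlyst 15
Reagents that add atoms: dimethyldioxirane, CC1(C)OO1
Why: Electrophilic oxygen transfer from the dioxirane to the γ-carbon C3 of the 2-silyloxyfuran (a vinylogous Rubottom-type oxidation known for 5-substituted silyloxyfurans) restores the butenolide with a hydroxyl group on C3 once the silyl group is lost on aqueous work-up.

Step 17
Reactants: 25 3-butyl-3-hydroxy butenolide
Product: 26 target CNP0248594.2
Conditions: TsOH·H2O (10 mol %), 4 Å MS, toluene, 70 °C
Reagents that add atoms: none
Why: Acid-catalysed dehydration of the lactol through the acyl oxocarbenium ion with loss of H8 (E1) gives the enol lactone under equilibrating conditions, which favour the (Z)-butylidene with the propyl chain turned away from C4, and the stereocentres C6, C7, C8' and C3' carry no acidic hydrogen and are not affected.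

## Compound list

1 | D-norleucine | N[C@H](CCCC)C(=O)O | starting material
2 | (R)-2-hydroxyhexanoic acid | O[C@H](CCCC)C(=O)O | intermediate
3 | methyl (R)-2-hydroxyhexanoate | O[C@H](CCCC)C(=O)OC | intermediate
4 | methyl (R)-2-acetoxyhexanoate | CC(=O)O[C@H](CCCC)C(=O)OC | intermediate
5 | (R)-5-butyl-4-hydroxyfuran-2(5H)-one | CCCC[C@H]1OC(=O)C=C1O | intermediate
6 | (R)-2-butyl-5-oxo-2,5-dihydrofuran-3-yl trifluoromethanesulfonate | CCCC[C@H]1OC(=O)C=C1OS(=O)(=O)C(F)(F)F | intermediate
7 | tributyl(vinyl)stannane | C=C[Sn](CCCC)(CCCC)CCCC | starting material
8 | (R)-5-butyl-4-vinylfuran-2(5H)-one | CCCC[C@H]1OC(=O)C=C1C=C | intermediate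
9 | 3-oxocyclobutanecarboxylic acid | O=C1CC(C1)C(=O)O | starting material
10 | 3-bromocyclobutanone | O=C1CC(Br)C1 | intermediate
11 | cyclobutenone | O=C1C=CC1 | intermediate
12 | (3R,6S,7R,7aR)-tricyclic keto lactone, C3a=C4 alkene, cis-fused cyclobutanone | CCCC[C@H]1OC(=O)[C@H]2C1=CC[C@H]1CC(=O)[C@@H]21 | intermediate
13 | (6S,7R)-3-butyl butenolide ketone, C3a=C7a alkene, C3 epimers | CCCCC1OC(=O)C2=C1CC[C@H]1CC(=O)[C@@H]21 | intermediate
14 | propanal | CCC=O | starting material
15 | dilithium dianion of 13 (furanolate and C8'=C3' enolate) | [Li+].[Li+].CCCCc1oc([O-])c2c1CC[C@H]1C=C([O-])[C@@H]21 | intermediate (not isolated)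
16 | β-hydroxy ketone, 1-hydroxypropyl at C8' | CCCCC1OC(=O)C2=C1CC[C@H]1C(C(O)CC)C(=O)[C@@H]21 | intermediate
17 | methanesulfonate of 16 | CCCCC1OC(=O)C2=C1CC[C@H]1C(C(CC)OS(C)(=O)=O)C(=O)[C@@H]21 | intermediate (not isolated)
18 | (E)-C8'-propylidene cyclobutanone | CCCCC1OC(=O)C2=C1CC[C@H]1/C(=C\CC)C(=O)[C@@H]21 | intermediate
19 | (6S,7R,8'R)-C8'-propyl cyclobutanone, C3 epimers | CCCCC1OC(=O)C2=C1CC[C@H]1[C@@H](CCC)C(=O)[C@@H]21 | intermediate
20 | ethyl 2-iodobenzoate | CCOC(=O)c1ccccc1I | starting material
21 | 2-(ethoxycarbonyl)phenylmagnesium chloride | CCOC(=O)c1ccccc1[Mg]Cl | intermediate (not isolated)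
22 | chloromagnesium tertiary alkoxide at C3' | CCCCC1OC(=O)C2=C1CC[C@H]1[C@@H](CCC)[C@](O[Mg]Cl)(c3ccccc3C(=O)OCC)[C@@H]21 | intermediate (not isolated)
23 | (6S,7R,8'R,3'R)-spirophthalide 3-butyl butenolide, C3 epimers | CCCCC1OC(=O)C2=C1CC[C@H]1[C@@H](CCC)[C@@]3(OC(=O)c4ccccc43)[C@@H]21 | intermediate
24 | 1-(triisopropylsilyloxy)furan derived from 23 | CCCCc1oc(O[Si](C(C)C)(C(C)C)C(C)C)c2c1CC[C@H]1[C@@H](CCC)[C@@]3(OC(=O)c4ccccc43)[C@@H]21 | intermediate
25 | 3-butyl-3-hydroxy butenolide, C3 epimers | CCCCC1(O)OC(=O)C2=C1CC[C@H]1[C@@H](CCC)[C@@]3(OC(=O)c4ccccc43)[C@@H]21 | intermediate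
26 | CNP0248594.2, (Z)-butylidene, 6S,7R,8'R,3'R | CCC/C=C1\OC(=O)C2=C1CC[C@H]1[C@@H](CCC)[C@@]3(OC(=O)c4ccccc43)[C@@H]21 | target

## Step count and risks

Total step count: 17. Longest linear sequence: 15 steps (steps 1 to 6 and 9 to 17); the cyclobutenone branch (steps 7 and 8) joins at step 9.

Steps most likely to fail:

1. Step 9. Both partners carry acceptor groups, so the cycloaddition may be slow enough that oligomerisation of cyclobutenone or self-dimerisation of the diene outruns it. The Lewis acid may also be held by the lactone carbonyl of the diene, and the alkyl substituent on C3a opposes the regiochemical preference set by the lactone carbonyl. Any leakage in endo or facial selectivity lowers the yield of the one useful diastereomer. Fallback: the dienophile is made more electrophilic with a removable bromine. Setting out from 11, addition of Br2 (CH2Cl2, −78 °C) should give 2,3-dibromocyclobutanone F1, and Et3N then eliminates HBr to 2-bromocyclobut-2-en-1-one F2. Cycloaddition of this with diene 8 in the same orientation should give the 7-bromo adduct F3. Zn dust in AcOH removes the bromine, the enolate being protonated at C7 on the only face that keeps the cis fusion, and the route is rejoined at 12.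

2. Step 11. Carbon–carbon bond formation may occur at the furanolate (C3 or C7a) instead of C8', the base may remove H7 instead of a C8' hydrogen, and the cyclobutanone enolate may self-condense. Fallback: the ketone is activated selectively as an enamine, which the lactone cannot form. Setting out from 13, condensation with pyrrolidine (benzene, 4 Å MS) should give the pyrrolidine enamine F4 with its double bond at C3'=C8', away from the ring fusion. Reaction of this with propanal 14 and hydrolysis with aqueous AcOH gives the alkylidene ketone directly, and the route is rejoined at 18.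

3. Step 14. The basic aryl magnesium reagent may enolise the hindered ketone, with epimerisation of the kinetically set C8' centre. It may also be consumed by the acidic C3–H, or attack the butenolide carbonyl, and the lactonisation of the hindered alkoxide may stall. Fallback: the aryl group is brought in at the alcohol oxidation level with a non-basic organocerium reagent. Setting out from 19, the reagent from commercial (2-bromobenzyloxy)(tert-butyl)dimethylsilane (n-BuLi, THF, −78 °C; then CeCl3) should add from the convex face to give the silyl-protected tertiary cyclobutanol F5. TBAF frees the benzylic diol F6. MnO2 (CH2Cl2, rt) oxidises the primary benzylic alcohol, and the lactol that closes onto the tertiary hydroxyl is oxidised on to the lactone, so the route is rejoined at 23.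

## Further compounds

F1 | step 9 | 2,3-dibromocyclobutanone | O=C1CC(Br)C1Br
F2 | step 9 | 2-bromocyclobut-2-en-1-one | O=C1C(Br)=CC1
F3 | step 9 | 7-bromo analogue of adduct 12 | CCCC[C@H]1OC(=O)[C@H]2C1=CC[C@H]1CC(=O)[C@@]21Br
F4 | step 11 | pyrrolidine enamine of 13 (C3'=C8') | CCCCC1OC(=O)C2=C1CC[C@H]1C=C(N3CCCC3)[C@@H]21
F5 | step 14 | tertiary cyclobutanol with 2-(tert-butyldimethylsilyloxymethyl)phenyl group at C3' | CCCCC1OC(=O)C2=C1CC[C@H]1[C@@H](CCC)[C@](O)(c3ccccc3CO[Si](C)(C)C(C)(C)C)[C@@H]21
F6 | step 14 | diol with 2-(hydroxymethyl)phenyl group at C3' | CCCCC1OC(=O)C2=C1CC[C@H]1[C@@H](CCC)[C@](O)(c3ccccc3CO)[C@@H]21
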